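Readings and results stem from a simulated flask with made-up constants.

Back larch as the best flask, and leave its bath and its clock as they are while I am away.

| flask | substrate | temperature | remark | time |
|---|---|---|---|---|
| epsilon | 1.3 mM | 50 °C | run made earlier |  |
| delta | 3 mM | 72 °C | run made earlier |  |
| larch | 2.0 mM | 80 °C |  | 2.0 min |
| cedar | 2.0 mM | 40 °C |  | 2.0 min |
| elm | 2.0 mM | 60 °C |  | 2.0 min |

| run | time / min | target / % | substrate / % |
|---|---|---|---|
| epsilon | 0.667 | 60.2 | 0 |
| epsilon | 1.33 | 61.6 | 1.3 |
| epsilon | 3.00 | 60.5 | 0 |
| epsilon | 4.00 | 59.5 | 0 |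
| epsilon | 6.00 | 60.5 | 0.3 |
| epsilon | 8.00 | 58.3 | 1.0 |
| epsilon | 12.0 | 59.9 | 0 |
| delta | 0.333 | 71.1 | 0 |
| delta | 0.667 | 71.0 | 1.1 |
| delta | 1.00 | 70.2 | 0.8 |
| delta | 1.33 | 69.5 | 0 |
| delta | 1.50 | 70.9 | 0 |
| delta | 2.00 | 70.6 | 1.4 |
| delta | 2.50 | 71.9 | 0.3 |

(standard deviation of a reading: 1 percentage point)

- the best flask by amount of target, in percent of the substrate charged; "all alike" if 1.5 percentage points covers them all (larch / cedar / elm / all alike)
- amount of target at the end, in percent of the substrate charged, larch
- amount of target at the end, in percent of the substrate charged, cedar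
- amount of target at the end, in percent of the substrate charged, elm

- what was read earlier has a scatter of 1 percentage point, one standard deviation
- in a conversion other conformer counts as not yet reacted

Here is what you will find. At the first sample, substrate reads 0% in the epsilon run and 0% in the delta run. Target then stays flat within the scatter, from 60.2% to 59.9% in epsilon. So waiting bought nothing in those runs, and the fraction to watch is what is left over, the part of the charge that isn't target.

Take the odds, target over that remainder, a kind of selectivity factor. Mean target is 60.1% in epsilon, so the odds are 1.50. In delta it is 70.7%, so the odds are 2.42.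

My rule is the doubling step, the temperature rise that doubles the odds, here 32.1 K. It is a bet read from two runs, and the charge changed between them too. Counted from delta, it gives odds of 2.87 in larch, so 74.2%. Elm gets 65.1% and cedar 54.8%.

The forecast, with slightly different numbers, names larch at 73.8%, elm at 65.2% and cedar at 54%: “The yield is therefore set by a fixed split, not by time”.

The flasks give 74.2% in larch, 65.6% in elm and 50.4% in cedar, so larch is best.

    substrate ⇌ other conformer (K = 3.08, k = 0.0260 s⁻¹, Ea = 87.0 kJ mol⁻¹, ΔH = −19.0 kJ mol⁻¹)
    substrate → target (k = 0.307 s⁻¹, Ea = 71.0 kJ mol⁻¹)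
    other conformer → isomer of the product A (k = 0.832 s⁻¹, Ea = 75.0 kJ mol⁻¹)
    target ⇌ isomer of the product B (K = 0.370, k = 0.443 s⁻¹, Ea = 94.0 kJ mol⁻¹, ΔH = −33.0 kJ mol⁻¹)
    substrate + target → side product (k = 6.12 M⁻¹ s⁻¹, Ea = 46.0 kJ mol⁻¹)
    (constants at 60 °C)

Cedar ends 4.4 percentage points below my reckoning. The largest single effect on the gap between larch and cedar is what the temperature does to the path from substrate to target: take that effect away and the gap of 24 points turns into −28 points. On a repeat of larch at 65 °C, the doubling step gives odds of 2.08, so 67.5%, and that flask gives 68.3%.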